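(The numbers in the tables were computed from invented constants, noise included.)

You cannot read product off these flasks: every reading is of starting material, so a fall tells you what left, not what it became. Before charging the amber flask you must choose whether its free catalyst stays at 0.0200 M, and that hangs on how much of the fall is the catalyst's work.

| setting | red | green | ochre | amber |
|---|---|---|---|---|
| starting material | 0.400 M | 0.800 M | 0.400 M | 1.40 M |
| free catalyst | 0.0200 M | 0.0200 M | 0.0400 M | 0.0200 M |
| time |  |  |  | 8.3 min |

- red run (time / min: [starting material] / M): 0.33: 0.3564; 0.57: 0.3259; 0.97: 0.2878; 1.7: 0.2311; 2.8: 0.1728; 4.9: 0.1119; 8.3: 0.0637
- green run (time / min: [starting material] / M): 0.33: 0.7248; 0.57: 0.6768; 0.97: 0.6009; 1.7: 0.4734; 2.8: 0.3348; 4.9: 0.1849; 8.3: 0.0945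
- ochre run (time / min: [starting material] / M): 0.33: 0.3365; 0.57: 0.3012; 0.97: 0.2450; 1.7: 0.1902; 2.8: 0.1333; 4.9: 0.0865; 8.3: 0.0556

(scatter of a reading: 0.002 M)

- reaction order in [free catalyst] at the outset, round the charge of the red run, defined at two percent of the starting material turned into product
- reaction order in [starting material] at the outset, round the charge of the red run, defined at two percent of the starting material turned into product (one fixed amount of product, the same in the runs compared)
- starting material in the amber run at 8.3 min, as a share of the starting material charged

- Overall: starting material -> product, with free catalyst as catalyst.
- Constant volume, constant temperature.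
- The analysis sees a species whether free or bound.
- An order is taken over about fifteen percent of the charge, up and down.

Over the first interval the red run falls at 0.132 M/min and the ochre run at 0.192 M/min, so twice the catalyst gives 1.45 times the fall. I suspect part of the fall needs no catalyst. The last two readings of each run give a fractional fall per minute: 0.166 /min for red, 0.197 /min for green and 0.130 /min for ochre. I take the ochre value, the lowest, as the background constant: the share of the starting material lost each minute without making product. From the early end, twice the red fall less the ochre fall leaves 0.0720 M/min, which also points to a loss without catalyst. I commit to the late value.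

| Run | First fall | Background part | Left for product |
|---|---|---|---|
| red | 0.132 M/min | 0.0492 M/min | 0.0830 M/min |
| green | 0.228 M/min | 0.0991 M/min | 0.129 M/min |
| ochre | 0.192 M/min | 0.0479 M/min | 0.145 M/min |

The last column gives me an order of 0.801 in free catalyst and, averaged across a doubling, 0.634 in starting material.

For amber, I give the catalyst green's 0.129 M/min on the way down to 0.800 M. Background at the mean 1.10 M adds 0.143 M/min by my reading of the constant. That stretch takes 2.21 min. Following green for the remaining time leaves 0.146 M, or 10.4% of the charge, so I leave the catalyst at 0.0200 M.

The forecast, which differs from me, gives orders of 0.5 and 0.85 and 12% left (9% to 16%), noting “Doubling catalyst raises the early rate only about 1.45-fold”.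

The simulation gives orders of 0.96 in free catalyst and 0.93 in starting material, with 10.1% left in amber.

    free catalyst + starting material ⇌ catalyst-substrate complex, settled at all times (0.9680 /M)
    catalyst-substrate complex + starting material ⇌ doubly bound catalyst, settled at all times (10.70 /M)
    doubly bound catalyst → product + catalyst-substrate complex (8.760 /min)
    2 free catalyst → 2 spent catalyst (18.24 /M/min)
    starting material → decomposed substrate (0.1206 /min)

Product forms at 0.088 M/min in the red run and 0.17 M/min in the ochre run, both where two percent of the red charge has turned. At 8.3 min, amber holds 0.142 M, on which the background constant as I read it from the ochre run, 0.130 /min, reckons a loss of 0.0184 M/min. In the green run by 1.7 min, the fall is 0.327 M, that reading reckons 0.141 M of it as background and leaves 0.186 M for product, while product reached 0.200 M at 1.67 min.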